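## Retrosynthetic overview
1. The target comes from its central MOM ether 17. The central naphthalene (unit B) is bought as naphthalene-1,8-diol. Only the hydroxylated rings of the outer units A and C are built.
2. Each outer naphthol comes from a 2-aryl-1,2-dihydronaphthalen-1-ol by oxidation and tautomerisation. That ring comes from ring-closing metathesis (C3=C4) of a styrene/vinyl pair.
3. Key disconnection: C1–C2 of both outer units. This is a two-fold intermolecular carbonyl allylation of 2-ethenyl-6-methoxybenzaldehyde 4 by the central bis[(E)-allylboronate] 12.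
4. 12 comes from 2,4-dibromide 8 (double Heck, reduction, acetate, borylation), and 8 from 8-methoxy-1-naphthol. Aldehyde 4 comes from 2,6-dimethoxybenzaldehyde.
5. Ring order: B and the two anisole rings are preformed. The phenolic rings of A and C close together in step 12 and aromatise together in step 13.

Assumption: the SMILES has no stereodescriptor and the molecule has no stereocentre. Neither biaryl axis is hindered enough to be configurationally stable at room temperature (2,2' carries two ortho OH; 4',2'' carries one ortho OH and one peri H). The compound is therefore made as drawn, and no asymmetric step is needed.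

## Route

Step 1
Reactants: 1 2,6-dimethoxybenzaldehyde
Product: 2 2-hydroxy-6-methoxybenzaldehyde
Conditions: BCl3 (1.1 equiv), CH2Cl2, −78 → 0 °C; then H2O
Reagents that add atoms: none
Why: Chelation-controlled Lewis-acid ether cleavage, in which BCl3 bridges the aldehyde oxygen and one flanking OMe, so exactly one methyl leaves as MeCl and the boron chelate blocks a second cleavage.

Step 2
Reactants: 2 2-hydroxy-6-methoxybenzaldehyde
Product: 3 2-formyl-3-methoxyphenyl trifluoromethanesulfonate
Conditions: Tf2O, pyridine, CH2Cl2, 0 °C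
Reagents that add atoms: trifluoromethanesulfonic anhydride, O=S(=O)(OS(=O)(=O)C(F)(F)F)C(F)(F)F
Why: Routine O-sulfonylation (triflation) of an acidic salicylaldehyde-type phenol, with no other nucleophilic site present.

Step 3
Reactants: 3 2-formyl-3-methoxyphenyl trifluoromethanesulfonate
Product: 4 2-ethenyl-6-methoxybenzaldehyde
Conditions: vinylboronic acid pinacol ester (1.3 equiv), PdCl2(dppf) (3 mol %), K3PO4, dioxane/H2O 10:1, 80 °C
Reagents that add atoms: vinylboronic acid pinacol ester, C=CB1OC(C)(C)C(C)(C)O1
Why: Suzuki–Miyaura vinylation, in which the ortho-formyl group speeds oxidative addition of the triflate and the aldehyde is inert to these conditions.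

Step 4
Reactants: 5 naphthalene-1,8-diol
Product: 6 8-methoxynaphthalen-1-ol
Conditions: MeI (1.0 equiv), K2CO3 (1.0 equiv), acetone, reflux
Reagents that add atoms: iodomethane, CI
Why: Williamson etherification that stops at the mono-ether, because the remaining OH is held in a peri hydrogen bond to the new OMe and only one equivalent each of base and MeI is used.

Step 5
Reactants: 6 8-methoxynaphthalen-1-ol
Product: 7 2,4-dibromo-8-methoxynaphthalen-1-ol
Conditions: NBS (2.05 equiv), MeCN, −10 → 0 °C
Reagents that add atoms: N-bromosuccinimide, O=C1CCC(=O)N1Br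
Why: Electrophilic aromatic bromination, in which the free OH outranks OMe as activator so para (C4) then ortho (C2) of the phenol ring react, while C5 is peri-blocked by the C4 bromine.

Step 6
Reactants: 7 2,4-dibromo-8-methoxynaphthalen-1-ol
Product: 8 2,4-dibromo-8-methoxy-1-(methoxymethoxy)naphthalene
Conditions: NaH, MOMCl, THF/DMF, 0 °C → rt
Reagents that add atoms: chloromethyl methyl ether, COCCl
Why: Williamson-type MOM protection of the acidic dibromonaphtholate with a small, very reactive electrophile, giving a group that has no arene able to intercept the aryl–palladium species of step 7.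

Step 7
Reactants: 8 2,4-dibromo-8-methoxy-1-(methoxymethoxy)naphthalene
Product: 9 dimethyl (2E,2'E)-3,3'-[5-methoxy-4-(methoxymethoxy)naphthalene-1,3-diyl]bis(prop-2-enoate)
Conditions: methyl acrylate (4 equiv), Pd(OAc)2 (8 mol %), P(o-tol)3 (20 mol %), Et3N, DMF, 110 °C
Reagents that add atoms: methyl acrylate, C=CC(=O)OC
Why: Two-fold Mizoroki–Heck reaction, in which syn insertion into the acrylate and syn β-hydride elimination give the (E)-cinnamate at both C–Br positions.

Step 8
Reactants: 9 dimethyl (2E,2'E)-3,3'-[5-methoxy-4-(methoxymethoxy)naphthalene-1,3-diyl]bis(prop-2-enoate)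
Product: 10 (2E,2'E)-3,3'-[5-methoxy-4-(methoxymethoxy)naphthalene-1,3-diyl]bis(prop-2-en-1-ol)
Conditions: iBu2AlH (DIBAL-H, 5 equiv), CH2Cl2, −78 → 0 °C; then aq. potassium sodium tartrate work-up
Reagents that add atoms: none
Why: Clean 1,2-reduction of enoates to allylic alcohols by DIBAL-H, which keeps the E geometry and leaves the MOM and methyl ethers intact at low temperature.

Step 9
Reactants: 10 (2E,2'E)-3,3'-[5-methoxy-4-(methoxymethoxy)naphthalene-1,3-diyl]bis(prop-2-en-1-ol)
Product: 11 (2E,2'E)-[5-methoxy-4-(methoxymethoxy)naphthalene-1,3-diyl]bis(prop-2-ene-3,1-diyl) diacetate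
Conditions: Ac2O, Et3N, DMAP (cat.), CH2Cl2, 0 °C → rt
Reagents that add atoms: acetic anhydride, CC(=O)OC(C)=O
Why: DMAP-catalysed acylation gives a storable allylic electrophile and avoids the very labile electron-rich cinnamyl halides.

Step 10
Reactants: 11 (2E,2'E)-[5-methoxy-4-(methoxymethoxy)naphthalene-1,3-diyl]bis(prop-2-ene-3,1-diyl) diacetate
Product: 12 2,2'-{[5-methoxy-4-(methoxymethoxy)naphthalene-1,3-diyl]bis[(2E)-prop-2-ene-3,1-diyl]}bis(4,4,5,5-tetramethyl-1,3,2-dioxaborolane)
Conditions: B2pin2 (2.4 equiv), Pd(dba)2 (5 mol %), DMSO, 50 °C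
Reagents that add atoms: bis(pinacolato)diboron, CC1(C)OB(OC1(C)C)B1OC(C)(C)C(C)(C)O1
Why: Miyaura-type allylic borylation, in which zerovalent palladium ionises each acetate to a π-allyl complex, the acetate ligand activates B2pin2 for transmetalation, and C–B bond formation at the unhindered terminus gives the linear (E)-allylboronate.

Step 11
Reactants: 12 the bis[(E)-allyl pinacol boronate] of step 10; 4 2-ethenyl-6-methoxybenzaldehyde (2.4 equiv)
Product: 14 2,2'-[5-methoxy-4-(methoxymethoxy)naphthalene-1,3-diyl]bis[1-(2-ethenyl-6-methoxyphenyl)but-3-en-1-ol] (anti in each arm; racemic mixture of arm-to-arm diastereomers), via bis(pinacol borate) ester 13 (not isolated)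
Conditions: toluene, 4 Å MS, 50 °C, 48 h; then H2O
Reagents that add atoms: none
Why: Two-fold carbonyl allylation (allylboration) through closed Zimmerman–Traxler chairs, which is irreversible and strictly γ-selective, so each aryl-bearing carbon bonds to an aldehyde carbon; the E-boronate sets anti relative configuration within each arm, and arm-to-arm control is unnecessary because all four centres are erased in step 13.

Step 12
Reactants: 14 2,2'-[5-methoxy-4-(methoxymethoxy)naphthalene-1,3-diyl]bis[1-(2-ethenyl-6-methoxyphenyl)but-3-en-1-ol]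
Product: 15 2,2'-[5-methoxy-4-(methoxymethoxy)naphthalene-1,3-diyl]bis(8-methoxy-1,2-dihydronaphthalen-1-ol) (cis in each ring; diastereomer mixture)
Conditions: second-generation Grubbs catalyst RuCl2(=CHPh)(PCy3)(H2IMes) (2 × 4 mol %), CH2Cl2 (5 mM), 40 °C; filtration through Et3N-washed silica
Reagents that add atoms: none
Why: Double ring-closing metathesis, in which the carbene loads on each terminal vinyl group and closes onto the neighbouring styrene to form a six-membered ring with loss of ethene, while an arm-to-arm closure would need an impossibly strained meta-bridged ring and the stereocentres are untouched.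

Step 13
Reactants: 15 2,2'-[5-methoxy-4-(methoxymethoxy)naphthalene-1,3-diyl]bis(8-methoxy-1,2-dihydronaphthalen-1-ol)
Product: 17 8,8',8''-trimethoxy-1'-(methoxymethoxy)-[2,2':4',2''-ternaphthalene]-1,1''-diol, via bis(2H-naphthalen-1-one) 16 (not isolated)
Conditions: Dess–Martin periodinane (2.1 equiv), NaHCO3 (excess), CH2Cl2, 0 °C, 30 min
Reagents that add atoms: none
Why: Buffered Dess–Martin oxidation of the two benzylic alcohols gives the keto tautomers of naphthols, which enolise at once with gain of aromaticity (keto–enol tautomerisation) and thereby remove all four stereocentres.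

Step 14
Reactants: 17 8,8',8''-trimethoxy-1'-(methoxymethoxy)-[2,2':4',2''-ternaphthalene]-1,1''-diol
Product: 18 8,8',8''-trimethoxy-[2,2':4',2''-ternaphthalene]-1,1',1''-triol (target)
Conditions: HCl (cat., 1.25 M in MeOH), MeOH/CH2Cl2, 40 °C, under argon
Reagents that add atoms: none
Why: Acid-catalysed acetal exchange (MOM cleavage) frees the central naphthol under conditions too mild to touch the aryl methyl ethers or to dehydrate the 2,2'-diol to a furan.

## Compound list
1 | 2,6-dimethoxybenzaldehyde | COc1cccc(OC)c1C=O | starting material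
2 | 2-hydroxy-6-methoxybenzaldehyde | COc1cccc(O)c1C=O | intermediate
3 | 2-formyl-3-methoxyphenyl trifluoromethanesulfonate | COc1cccc(OS(=O)(=O)C(F)(F)F)c1C=O | intermediate
4 | 2-ethenyl-6-methoxybenzaldehyde | COc1cccc(C=C)c1C=O | intermediate
5 | naphthalene-1,8-diol | Oc1cccc2cccc(O)c12 | starting material
6 | 8-methoxynaphthalen-1-ol | COc1cccc2cccc(O)c12 | intermediate
7 | 2,4-dibromo-8-methoxynaphthalen-1-ol | COc1cccc2c(Br)cc(Br)c(O)c12 | intermediate
8 | 2,4-dibromo-8-methoxy-1-(methoxymethoxy)naphthalene | COCOc1c(Br)cc(Br)c2cccc(OC)c12 | intermediate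
9 | dimethyl (2E,2'E)-3,3'-[5-methoxy-4-(methoxymethoxy)naphthalene-1,3-diyl]bis(prop-2-enoate) | COC(=O)/C=C/c1cc(/C=C/C(=O)OC)c2cccc(OC)c2c1OCOC | intermediate
10 | (2E,2'E)-3,3'-[5-methoxy-4-(methoxymethoxy)naphthalene-1,3-diyl]bis(prop-2-en-1-ol) | OC/C=C/c1cc(/C=C/CO)c2cccc(OC)c2c1OCOC | intermediate
11 | diacetate of 10 | CC(=O)OC/C=C/c1cc(/C=C/COC(C)=O)c2cccc(OC)c2c1OCOC | intermediate
12 | bis[(E)-allyl pinacol boronate] of the central naphthalene | COCOc1c(/C=C/CB2OC(C)(C)C(C)(C)O2)cc(/C=C/CB2OC(C)(C)C(C)(C)O2)c2cccc(OC)c12 | intermediate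
13 | bis(pinacol borate) ester of 14 (not isolated; sp3 centres as in 14) | C=CC(C(OB1OC(C)(C)C(C)(C)O1)c1c(C=C)cccc1OC)c1cc(C(C=C)C(OB2OC(C)(C)C(C)(C)O2)c2c(C=C)cccc2OC)c2cccc(OC)c2c1OCOC | intermediate
14 | 2,2'-[5-methoxy-4-(methoxymethoxy)naphthalene-1,3-diyl]bis[1-(2-ethenyl-6-methoxyphenyl)but-3-en-1-ol] (anti in each arm; racemic diastereomer mixture, so centres are left unassigned in the SMILES) | C=CC(C(O)c1c(C=C)cccc1OC)c1cc(C(C=C)C(O)c2c(C=C)cccc2OC)c2cccc(OC)c2c1OCOC | intermediate
15 | 2,2'-[5-methoxy-4-(methoxymethoxy)naphthalene-1,3-diyl]bis(8-methoxy-1,2-dihydronaphthalen-1-ol) (cis in each ring; diastereomer mixture, centres unassigned) | COCOc1c(C2C=Cc3cccc(OC)c3C2O)cc(C2C=Cc3cccc(OC)c3C2O)c2cccc(OC)c12 | intermediate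
16 | 2,2'-[5-methoxy-4-(methoxymethoxy)naphthalene-1,3-diyl]bis(8-methoxynaphthalen-1(2H)-one) (not isolated) | COCOc1c(C2C=Cc3cccc(OC)c3C2=O)cc(C2C=Cc3cccc(OC)c3C2=O)c2cccc(OC)c12 | intermediate
17 | 8,8',8''-trimethoxy-1'-(methoxymethoxy)-[2,2':4',2''-ternaphthalene]-1,1''-diol | COCOc1c(-c2ccc3cccc(OC)c3c2O)cc(-c2ccc3cccc(OC)c3c2O)c2cccc(OC)c12 | intermediate
18 | 8,8',8''-trimethoxy-[2,2':4',2''-ternaphthalene]-1,1',1''-triol (CNP0482979.0) | COc1cccc2ccc(-c3cc(-c4ccc5cccc(OC)c5c4O)c4cccc(OC)c4c3O)c(O)c12 | target

## Step count and weak points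
Total steps: 14. Longest linear sequence: 11 (steps 4–14, from 5 to 18). Steps 1–3 form the side branch to aldehyde 4.

Step 5 (regiochemistry and extent of the dibromination). The risk is bromine entering the anisole ring, or an uneven mixture of mono- and dibromide.
- The fallback sets out from 6 and fixes the two positions by different reactions.
- OH-directed ortho-formylation (MgCl2, Et3N, paraformaldehyde, MeCN, reflux) gives 1-hydroxy-8-methoxy-2-naphthaldehyde F1.
- One equivalent of NBS then finds only the para position of the phenol ring free and gives 4-bromo-1-hydroxy-8-methoxy-2-naphthaldehyde F2.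
- NaH/MOMCl gives 4-bromo-8-methoxy-1-(methoxymethoxy)-2-naphthaldehyde F3.
- Horner–Wadsworth–Emmons olefination with trimethyl phosphonoacetate and NaH gives methyl (E)-3-[4-bromo-8-methoxy-1-(methoxymethoxy)naphthalen-2-yl]prop-2-enoate F4.
- A single Heck reaction of F4 with methyl acrylate comes back to the route at 9.

Step 11 (two additions of a γ-aryl allylboronate to a 2,6-disubstituted benzaldehyde). The risk is a slow or incomplete second addition. The same fallback also covers a poor borylation in step 10.
- The fallback sets out from 10 and replaces boron by a much more reactive allyl metal.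
- An Appel reaction (CBr4, PPh3, CH2Cl2, 0 °C) gives 2,4-bis[(E)-3-bromoprop-1-enyl]-8-methoxy-1-(methoxymethoxy)naphthalene F5.
- F5 is used crude and at once in a Barbier reaction with indium powder and aldehyde 4 in DMF at room temperature.
- The γ-selective allylindium addition comes back to the route at 14.

Step 13 (oxidation and aromatisation). The risks are dehydration of 15 to 2-arylnaphthalenes, with loss of the C1 oxygens, and over-oxidation of the freed naphthols by periodinane.
- The fallback sets out from 14 and reverses the order of events.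
- Buffered Dess–Martin oxidation of the open-chain diol gives 2,2'-[5-methoxy-4-(methoxymethoxy)naphthalene-1,3-diyl]bis[1-(2-ethenyl-6-methoxyphenyl)but-3-en-1-one] F6, which is kept away from base and silica to avoid alkene conjugation.
- Double ring-closing metathesis with the second-generation Grubbs catalyst in CH2Cl2 at 40 °C then gives 16, which tautomerises in the flask.
- This sequence comes back to the route at 17. No dihydronaphthol is ever formed, and no oxidant is present when the naphthols appear.

## Further compounds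
F1 | step 5 | 1-hydroxy-8-methoxy-2-naphthaldehyde | COc1cccc2ccc(C=O)c(O)c12
F2 | step 5 | 4-bromo-1-hydroxy-8-methoxy-2-naphthaldehyde | COc1cccc2c(Br)cc(C=O)c(O)c12
F3 | step 5 | 4-bromo-8-methoxy-1-(methoxymethoxy)-2-naphthaldehyde | COCOc1c(C=O)cc(Br)c2cccc(OC)c12
F4 | step 5 | methyl (E)-3-[4-bromo-8-methoxy-1-(methoxymethoxy)naphthalen-2-yl]prop-2-enoate | COCOc1c(/C=C/C(=O)OC)cc(Br)c2cccc(OC)c12
F5 | step 11 | 2,4-bis[(E)-3-bromoprop-1-enyl]-8-methoxy-1-(methoxymethoxy)naphthalene | COCOc1c(/C=C/CBr)cc(/C=C/CBr)c2cccc(OC)c12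
F6 | step 13 | 2,2'-[5-methoxy-4-(methoxymethoxy)naphthalene-1,3-diyl]bis[1-(2-ethenyl-6-methoxyphenyl)but-3-en-1-one] | C=CC(C(=O)c1c(C=C)cccc1OC)c1cc(C(C=C)C(=O)c2c(C=C)cccc2OC)c2cccc(OC)c2c1OCOC
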